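The numbers in the tables are simulated for substances that don't exist; noise was put on by code.

Compare the start of the north-east run with its end: J falls with a first-order constant of 0.709 min⁻¹ over the first 1.00 min, but with a smaller 0.478 min⁻¹ from 3.00 min to 5.00 min. One first-order decay cannot hold two constants.

| setting | west | north-west | north-east | flask |
|---|---|---|---|---|
| J | 0.10 M | 0.10 M | 0.050 M | 0.10 M |
| Q | 4.2 mM | 6.6 mM | 3 mM | 3.00 mM |
| remark | run made earlier | run made earlier | run made earlier |  |
| time |  |  |  | 5.0 min |

| run | time / min | J / % | L / % |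
|---|---|---|---|
| west | 0.833 | 40.8 | 33.1 |
| west | 1.50 | 22.6 | 45.3 |
| west | 2.50 | 10.7 | 54.0 |
| west | 3.00 | 7.4 | 57.3 |
| west | 4.00 | 4.4 | 60.6 |
| west | 5.00 | 2.1 | 63.6 |
| north-west | 0.833 | 32.0 | 44.9 |
| north-west | 1.50 | 15.6 | 58.6 |
| north-west | 2.50 | 5.7 | 67.5 |
| north-west | 3.00 | 4.5 | 70.3 |
| north-west | 4.00 | 1.5 | 71.7 |
| north-west | 5.00 | 0 | 72.8 |
| north-east | 1.00 | 49.2 | 31.9 |
| north-east | 2.00 | 27.0 | 49.3 |
| north-east | 3.00 | 16.4 | 57.3 |
| north-east | 4.00 | 8.6 | 63.9 |
| north-east | 5.00 | 6.3 | 66.6 |

(scatter of a reading: 0.5 percentage points)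

- Q is the free proton; pH is minus the decimal logarithm of its molar concentration

- part of the J that has reacted at 5.0 min
- pH of the solution at 5.0 min

Don't blame Q: north-east loses 0.0469 M of J on 3 mM of Q and keeps running, so treat [Q] as steady and the pH as that of the charge. Instead, suppose pseudo-first-order routes to L and beside them a route of second order in J. In the first interval of north-east, L takes 62.8% of the J lost, at a mean [J] of 0.0351 M. Define the crossover concentration, the [J] at which the two kinds of route draw J equally, and read it as 0.0592 M.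

Let s be charged [J] over crossover. Then the reciprocal of the fraction of J left, plus s, grows exponentially from its starting value with constant κ. The last north-east reading gives κ = 0.441 min⁻¹. The flask has the same [Q] and twice the J, so s = 1.69. I reckon 4.41% left, so 95.6% reacted.

The forecast, holding that “I take Q as essentially constant”, says 96% and pH 2.53. The flask gives 95.8% and pH 2.52.

    J + Q → D + Q + L (k = 2.20 L mol⁻¹ s⁻¹)
    D ⇌ Z + Q, settled at all times (K = 2.00 × 10⁻⁶ M)
    J → D + L (k = 9.30 × 10⁻⁴ s⁻¹)
    2 J → X (k = 0.0620 L mol⁻¹ s⁻¹)
    D → G (k = 0.160 s⁻¹)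

Carry the same crossover and κ to the flask stopped at 3.0 min: they give 11.9% of J left, and it holds 11.6%. In the flask, [J] is down to 0.0598 M at 0.500 min, about the crossover, and the step joining two J into X has 78% of its turnover up to 5.0 min behind it by 1.00 min. The routes to L then ran on while J fell to 4.22%, D passed to G, and at 5.00 min L stands at 55.0%, X at 40.7% and G at 0.0548 M.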